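The readings stem from a simulated flask with made-up constants; noise was put on by code.

Two questions stand on this flask: how much target it holds at 3.0 min as a percentage of the solid substrate charged, and how near the dissolved starting material then comes to saturation.

| flask | solid substrate | remark | time |
|---|---|---|---|
| Wednesday's | 1 M | run made earlier |  |
| Thursday's | 2.2 M | run made earlier |  |
| flask | 1.5 M |  | 3.0 min |

| run | time / min | target / % | starting material / % |
|---|---|---|---|
| Wednesday's | 0.833 | 2.1 | 20.8 |
| Wednesday's | 1.50 | 5.3 | 27.1 |
| Wednesday's | 2.50 | 16.6 | 31.9 |
| Wednesday's | 3.00 | 25.2 | 31.3 |
| Thursday's | 0.833 | 0 | 9.0 |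
| Thursday's | 1.50 | 2.1 | 10.9 |
| Thursday's | 2.50 | 6.0 | 12.5 |
| Thursday's | 3.00 | 11.5 | 13.7 |

(each reading ± 1 percentage point)

- the target standing at 3.0 min, as a percentage of the solid substrate charged
- concentration of starting material in solution at 3.0 min, in percent of saturation

- solid, in amounts per volume of the solution: solid substrate
- what may be going on: solid substrate <-> starting material; intermediate <-> target; intermediate <-> isomer of the product; starting material -> intermediate
- at the start none of the solid substrate is in solution
- starting material means what is dissolved; the solid is not counted in it

Percentages hide what the two runs share. At 3.00 min, Wednesday's target reads 25.2% and Thursday's 11.5%, a ratio of 2.19, while Thursday's charge is 2.20 times Wednesday's. Multiplied by their charges, the readings give 0.252 M and 0.253 M, so in these two runs the target concentration at that time reads as zero order in the charge, within the scatter. Their mean, 0.253 M, is the quantity carried here: c, the target concentration read at that time while solid stands.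

Turned round, the opposite outcome asks that the solid of this flask be gone before 3.0 min. Yet Wednesday's run, charged with 1 M, still reads the target concentration of Thursday's at that time, and this flask holds 1.50 times Wednesday's charge. My reckoning is therefore c divided by 1.5 M, which gives 16.9%.

The forecast reads the runs the same way, that the “absolute concentrations barely depend on loading”, and gives 16.8% (14.5% to 19%) of target and 52% (30% to 78%) of saturation.

The flask gives 16.4% and 41.2%, the latter 11 percentage points below the forecast.

    solid substrate ⇌ starting material, rate k1*(cs1 - [starting material]) while solid is left; crystals form when [starting material] > cs1 (solubility = 0.760 M, k = 0.00940 s⁻¹)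
    intermediate ⇌ target (K = 8.90, k = 0.00940 s⁻¹)
    intermediate ⇌ isomer of the product (K = 2.20, k = 1.10 × 10⁻⁴ s⁻¹)
    starting material → intermediate (k = 0.0130 s⁻¹)

This flask's target comes to 0.246 M, with solid at 41.5% of the charge. On a neighbour charged with 0.90 M, c gives 28.1%, and that neighbour stands at 27.3%, which is 0.246 M of target, with solid at 2.50% of its charge.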